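**Plan**

1. Locants: ε-lactone ring A = C10–C1=C2–C3(=O)–O–C4(CH3)2–C5; ring B = C5–C6–C7–C8–C9–C10; ring C = C8–C9–C11–C12–C13(=CH2)–C14; bridge C14–C15(OH)–C16H2–C12; γ-lactone C14–C19(=O)–O–C17H(CH3)–C15; β = face of the C10 methyl.
2. Retrosynthetic cuts, in order: C13=CH2 (methylenation), C1=C2 (dehydrogenation), O–C4 (Baeyer–Villiger of a cyclohexanone ring A), O–C19 and C14–C15 (lactonization/aldol), C12–C16 (alkylation), C8–C14 (cation–enol cyclization), C11–C12 (dianion alkylation), and last C9–C10, undone by a retro-1,2-shift that contracts ring B to a cyclopentanol.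
3. Enabling feature: in ring B the quaternary C10 is followed by C9, which carries the one-carbon branch C11, and then by C8, an sp3 carbon that can be a ketone. This C10–C9(C11)–C8 array is what a halonium-induced semipinacol shift of a 1-vinylcyclopentanol leaves (C8 = carbinol carbon, C9/C11 = vinyl group, C10 = migrating carbon).
4. Forward: ring A and the five-membered precursor of ring B come from (R)-7a-methyl-tetrahydroindene-1,5-dione. Ring enlargement gives ring B (key step), SnCl4 cyclization closes ring C, and aldol/lactonization closes ring D and the γ-lactone. Ring A is then enlarged to the ε-lactone, C13 is methylenated and C1=C2 is introduced last.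
5. Stereochemistry: C10 from the enedione; C5 by hydroxyl-directed hydrogenation; C9 and C8 (and epimerizable C12, C14) in the cation–enol cyclization, relayed from C10; C12 quaternary centre by axial alkylation; C17 from (R)-methyl lactate; C15 by the lactonization, which only one aldol epimer can undergo.

Key step: step 8

Remark: C9 of 9, C8 of 11 and C12 of 14 are not controlled and are erased in later steps, so their SMILES carry no descriptor at those centres; the (R)-enedione 1 and (R)-methyl lactate are taken as commercial.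

**Route**

Step 1
Reactants: 1 (R)-7a-methyl-2,3,7,7a-tetrahydro-1H-indene-1,5(6H)-dione
Product: 2 C8 ethylene ketal of 1 (dioxolane on the cyclopentanone carbon)
Conditions: ethylene glycol, p-TsOH (cat.), benzene, reflux, water removal
Reagents that add atoms: ethylene glycol, OCCO
Why: Acid-catalysed ketalization should take the saturated cyclopentanone in preference to the conjugated enone, which masks C8 for the enolate chemistry at C4.

Step 2
Reactants: 2 C8 ethylene ketal of 1
Product: 3 4,4-dimethyl-Δ5(6) 3-ketone (C8 dioxolane)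
Conditions: t-BuOK, t-BuOH, rt; MeI, 0 °C → rt
Reagents that add atoms: iodomethane, CI
Why: Deconjugative α,α-dimethylation through the extended dienolate installs both C4 methyl groups and moves the double bond to C5=C6.

Step 3
Reactants: 3 4,4-dimethyl-Δ5(6) 3-ketone
Product: 4 3α-alcohol (OH trans to the C10 methyl)
Conditions: L-Selectride, THF, −78 °C; then NaOH, H2O2
Reagents that add atoms: none
Why: Reduction of the neopentyl ketone with a bulky trialkylborohydride should occur by equatorial attack and give the axial 3α-alcohol, which is needed on the α-face to direct the next step.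

Step 4
Reactants: 4 3α-alcohol
Product: 5 5α-H trans-hydrindane 3α-ol (C8 dioxolane)
Conditions: [Ir(cod)(PCy3)(py)]PF6 (5 mol %), H2 (1 atm), CH2Cl2, rt
Reagents that add atoms: none
Why: Hydroxyl-directed homogeneous hydrogenation should deliver hydrogen to C5/C6 from the face of the homoallylic 3α-OH, setting H5 anti to the C10 methyl (trans ring fusion).

Step 5
Reactants: 5 trans-hydrindane 3α-ol
Product: 6 3α-tert-butyldimethylsilyl ether of 5
Conditions: TBSOTf, 2,6-lutidine, CH2Cl2, 0 °C
Reagents that add atoms: tert-butyldimethylsilyl triflate, CC(C)(C)[Si](C)(C)OS(=O)(=O)C(F)(F)F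
Why: Silylation with the silyl triflate protects the hindered axial alcohol for the organometallic and Lewis-acid steps.

Step 6
Reactants: 6 3α-TBS ether
Product: 7 3α-(TBSO)-4,4,10β-trimethyl-trans-hydrindan-8-one (5α-H)
Conditions: 1 M HCl, THF, 0 °C → rt
Reagents that add atoms: water, O
Why: Acetal hydrolysis frees the cyclopentanone while the hindered secondary silyl ether should survive brief mild acid.

Step 7
Reactants: 7 trans-hydrindan-8-one
Product: 8 8α-vinyl-8β-hydroxy carbinol (1-vinylcyclopentanol)
Conditions: vinylmagnesium bromide, THF, −20 °C → rt; aq. NH4Cl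
Reagents that add atoms: vinylmagnesium bromide, C=C[Mg]Br
Why: Grignard addition to the neopentyl ketone should occur anti to the angular methyl, as with 17-keto steroids; the C8 configuration is irrelevant because C8 becomes a ketone again.

Step 8
Reactants: 8 8α-vinyl-8β-hydroxy carbinol
Product: 10 3α-(TBSO)-4,4,10β-trimethyl-9-methylene-trans-decalin-8-one (5α-H), via bromomethyl ketone 9 (not isolated)
Conditions: NBS, CH2Cl2, −20 → 0 °C; then DBU, 0 °C → rt
Reagents that add atoms: none
Why: NBS delivers Br+ to the terminal vinyl carbon C11, and the C8–C10 σ-bond of the cyclopentanol migrates to C9 anti to the bromonium bridge while C8–OH collapses to the ketone (halonium-induced semipinacol rearrangement), so the five-membered ring gains C9 and becomes ring B; DBU then removes HBr from the β-bromo ketone (E1cB) to give the exocyclic enone. The closest known reactions are the positive-halogen ring enlargement of 1-vinylcycloalkanols to 2-(halomethyl)cycloalkanones and the D-homoannulation of 17-hydroxy-17-vinyl steroids. Ring B is formed by ring enlargement (1,2-alkyl shift with inversion at C9, formally a 3-exo-tet opening of the bromonium ion by the migrating bond), not by a cyclization. C10 migrates with retention, so its configuration from 1 is carried into the new C9–C10 bond; C9 is set anti to bromine but is erased in the elimination. The step needs migration of the quaternary C10 rather than the methylene C7, which the higher migratory aptitude of the fully substituted, more electron-rich carbon and relief of strain at the trans-hydrindane junction should secure. The vinyl group is the only π-bond in 8, so no other site competes for the halonium ion.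

Step 9
Reactants: 10 9-methylene-trans-decalin-8-one
Product: 11 8-methyl-9-methylene-decalin-8-ol (tertiary allylic alcohol)
Conditions: MeLi, Et2O, −78 °C; aq. NH4Cl
Reagents that add atoms: methyllithium, [Li]C
Why: 1,2-Addition of the hard organolithium to the α-methylene ketone brings in the C8 methyl; the carbinol configuration is lost in the next step.

Step 10
Reactants: 11 tertiary allylic alcohol
Product: 12 9-(bromomethyl)-3α-(TBSO)-4,4,8,10β-tetramethyl-Δ8(9)-octalin (5α-H)
Conditions: PBr3, pyridine (cat.), Et2O, −10 → 0 °C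
Reagents that add atoms: phosphorus tribromide, BrP(Br)Br
Why: Allylic bromination with SN2′ transposition (as in linalool to geranyl bromide) should give the primary bromide at C11 and the tetrasubstituted C8=C9 alkene.

Step 11
Reactants: 12 allylic bromide; 13 methyl 3-oxopentanoate
Product: 14 methyl 4-methyl-3-oxo-5-(octalin-9-yl)pentanoate (C12 epimers)
Conditions: 13, NaH, THF, 0 °C; n-BuLi, 0 °C; then 12, 0 °C → rt; aq. NH4Cl
Reagents that add atoms: none
Why: γ-Alkylation of the β-keto ester dianion forms C11–C12 and brings in C12 (with its methyl), C13, C14 and the C19 ester.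

Step 12
Reactants: 14 octalinyl β-keto ester
Product: 15 tricyclic β-keto ester (rings A/B/C; 5α,9α-H; 8β,10β-CH3; 12α,14α-H)
Conditions: SnCl4, CH2Cl2, −78 → 0 °C; aq. NaHCO3
Reagents that add atoms: none
Why: In this protic-initiated cation–olefin cyclization terminated by the β-keto ester enol (as with dihydro-β-ionone-derived keto esters), C9 should be protonated anti to the axial C10 methyl and the tertiary C8 cation trapped by C14 through a chair transition state, giving the trans-anti-trans tricycle; C12 and C14 equilibrate to equatorial methyl and ester.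

Step 13
Reactants: 16 methyl (R)-2-hydroxypropanoate
Product: 17 methyl (R)-2-(tert-butyldimethylsilyloxy)propanoate
Conditions: TBSCl, imidazole, DMF, rt
Reagents that add atoms: tert-butyldimethylsilyl chloride, CC(C)(C)[Si](C)(C)Cl
Why: Standard silylation protects the lactate hydroxyl, which later becomes the lactone oxygen at C17.

Step 14
Reactants: 17 TBS-protected (R)-lactate
Product: 19 (R)-2-(TBSO)-3-methylene-4-(trimethylsilyl)butane (allylsilane), via bis-adduct carbinol 18 (not isolated)
Conditions: Me3SiCH2MgCl, CeCl3, THF, −78 °C → rt; then SiO2, CH2Cl2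
Reagents that add atoms: (trimethylsilyl)methylmagnesium chloride, C[Si](C)(C)C[Mg]Cl
Why: Double addition of the non-basic organocerium reagent to the ester followed by Peterson elimination turns the ester carbon into the 2-substituted allylsilane without touching the adjacent stereocentre.

Step 15
Reactants: 19 allylsilane
Product: 20 (R)-3-(bromomethyl)-2-(TBSO)but-3-ene (allyl bromide)
Conditions: NBS, propylene oxide, CH2Cl2, −78 °C
Reagents that add atoms: N-bromosuccinimide, BrN1C(=O)CCC1=O
Why: Electrophilic bromodesilylation (SE2′) of the allylsilane gives the allyl bromide; the allyl unit is symmetrical, so the transposition is without consequence.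

Step 16
Reactants: 15 tricyclic β-keto ester; 20 allyl bromide
Product: 21 C12-alkylated β-keto ester (12α-CH2C(=CH2)CH(OTBS)CH3 axial; 12β-CH3)
Conditions: LDA (2.3 equiv), THF–DMPU, −78 → −20 °C; then 20, −78 → 0 °C
Reagents that add atoms: none
Why: γ-Alkylation of the β-keto ester dianion should take place by axial attack on the α-face of C12 (anti to the axial C8 methyl), making C12 quaternary with the new chain in the axial position needed for bridging to C14.

Step 17
Reactants: 21 C12-alkylated β-keto ester
Product: 22 1,4-diketone (side chain C16H2–C15(=O)–C17H(OTBS)CH3)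
Conditions: OsO4 (cat.), NaIO4, 2,6-lutidine, dioxane–H2O, rt
Reagents that add atoms: sodium periodate, [Na+].[O-]I(=O)(=O)=O
Why: Lemieux–Johnson oxidation cleaves the only unhindered alkene to the C15 ketone, while the hindered, hydrogen-bonded tetrasubstituted enol of the β-keto ester should be spared.

Step 18
Reactants: 22 1,4-diketone
Product: 25 pentacyclic hydroxy γ-lactone 3α-ol (13-ketone; 15-OH anti to the C13 bridge; 17R), via diol diketone 23 (not isolated), via aldol adduct 24 (not isolated)
Conditions: HF·pyridine, THF, 0 °C → rt; then DBU (cat.), CH2Cl2, rt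
Reagents that add atoms: none
Why: After desilylation, the reversible intramolecular aldol addition of C14 to the C15 ketone (bridged ketol formation) closes ring D, and only the epimer whose 1-hydroxyethyl group lies syn to the C13 bridge can lactonize with the C19 ester, so transesterification sets C15 under thermodynamic control.

Step 19
Reactants: 25 hydroxy γ-lactone 3α-ol
Product: 26 3,13-diketone
Conditions: DMP, NaHCO3, CH2Cl2, rt
Reagents that add atoms: none
Why: Dess–Martin oxidation converts the secondary C3 alcohol to the ketone and cannot touch the tertiary C15 alcohol.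

Step 20
Reactants: 26 3,13-diketone
Product: 27 saturated ε-lactone (ring A; 13-ketone)
Conditions: mCPBA, NaHCO3, CH2Cl2, rt
Reagents that add atoms: meta-chloroperoxybenzoic acid, OOC(=O)c1cccc(Cl)c1
Why: In the Baeyer–Villiger oxidation the quaternary C4 migrates to oxygen, and the C13 ketone, flanked by two quaternary bridgeheads, should react more slowly.

Step 21
Reactants: 27 ε-lactone 13-ketone
Product: 28 1,2-dihydro derivative of the target (C13 exo-methylene)
Conditions: Zn, CH2Br2, TiCl4, THF–CH2Cl2, 0 °C → rt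
Reagents that add atoms: dibromomethane, BrCBr
Why: Takai–Lombardo methylenation is non-basic, suited to hindered non-enolizable ketones, and leaves both lactones untouched.

Step 22
Reactants: 28 1,2-dihydro derivative of the target
Product: 30 target, via 2-phenylselanyl lactone 29 (not isolated)
Conditions: LDA (2.2 equiv), THF, −78 °C; PhSeBr; then H2O2, pyridine, CH2Cl2, 0 °C
Reagents that add atoms: none
Why: C2 is the only enolizable position, so α-selenenylation of the ε-lactone enolate followed by selenoxide syn-elimination toward C1 should give the ring-constrained cis C1=C2 enoate.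

**Compound list**

1 | (R)-7a-methyl-2,3,7,7a-tetrahydro-1H-indene-1,5(6H)-dione | O=C1[C@]2(C)CCC(=O)C=C2CC1 | starting material
2 | C8 ethylene ketal of 1 | O1CCOC13[C@]2(C)CCC(=O)C=C2CC3 | intermediate
3 | 4,4-dimethyl-Δ5(6) 3-ketone, C8 dioxolane | O1CCOC13[C@]2(C)CCC(=O)C(C)(C)C2=CC3 | intermediate
4 | 3α-alcohol of 3 (OH trans to C10 methyl) | O1CCOC13[C@]2(C)CC[C@H](O)C(C)(C)C2=CC3 | intermediate
5 | 5α-H trans-hydrindane 3α-ol, C8 dioxolane | O1CCOC13[C@]2(C)CC[C@H](O)C(C)(C)[C@H]2CC3 | intermediate
6 | 3α-TBS ether of 5 | O1CCOC13[C@]2(C)CC[C@H](O[Si](C)(C)C(C)(C)C)C(C)(C)[C@H]2CC3 | intermediate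
7 | 3α-(TBSO)-4,4,10β-trimethyl-trans-hydrindan-8-one | O=C1[C@]2(C)CC[C@H](O[Si](C)(C)C(C)(C)C)C(C)(C)[C@H]2CC1 | intermediate
8 | 8α-vinyl-8β-hydroxy carbinol | C=C[C@]1(O)[C@]2(C)CC[C@H](O[Si](C)(C)C(C)(C)C)C(C)(C)[C@H]2CC1 | intermediate
9 | 9-(bromomethyl)-3α-(TBSO)-4,4,10β-trimethyl-trans-decalin-8-one (C9 not defined) | O=C1C(CBr)[C@]2(C)CC[C@H](O[Si](C)(C)C(C)(C)C)C(C)(C)[C@H]2CC1 | intermediate
10 | 3α-(TBSO)-4,4,10β-trimethyl-9-methylene-trans-decalin-8-one | O=C1C(=C)[C@]2(C)CC[C@H](O[Si](C)(C)C(C)(C)C)C(C)(C)[C@H]2CC1 | intermediate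
11 | 3α-(TBSO)-4,4,8,10β-tetramethyl-9-methylene-trans-decalin-8-ol (C8 not defined) | CC1(O)C(=C)[C@]2(C)CC[C@H](O[Si](C)(C)C(C)(C)C)C(C)(C)[C@H]2CC1 | intermediate
12 | 9-(bromomethyl)-3α-(TBSO)-4,4,8,10β-tetramethyl-Δ8(9)-octalin (5α-H) | CC1=C(CBr)[C@]2(C)CC[C@H](O[Si](C)(C)C(C)(C)C)C(C)(C)[C@H]2CC1 | intermediate
13 | methyl 3-oxopentanoate | CCC(=O)CC(=O)OC | starting material
14 | methyl 4-methyl-3-oxo-5-(octalin-9-yl)pentanoate (C12 epimers) | CC1=C(CC(C)C(=O)CC(=O)OC)[C@]2(C)CC[C@H](O[Si](C)(C)C(C)(C)C)C(C)(C)[C@H]2CC1 | intermediate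
15 | tricyclic β-keto ester: methyl 3α-(TBSO)-4,4,8β,10β,12β-pentamethyl-13-oxo-perhydrophenanthrene-14β-carboxylate (5α,9α,12α,14α-H) | O=C1[C@@H](C)C[C@H]3[C@]4(C)CC[C@H](O[Si](C)(C)C(C)(C)C)C(C)(C)[C@H]4CC[C@]3(C)[C@H]1C(=O)OC | intermediate
16 | methyl (R)-2-hydroxypropanoate | C[C@@H](O)C(=O)OC | starting material
17 | methyl (R)-2-(tert-butyldimethylsilyloxy)propanoate | C[C@@H](O[Si](C)(C)C(C)(C)C)C(=O)OC | intermediate
18 | (R)-3-(TBSO)-1-(trimethylsilyl)-2-[(trimethylsilyl)methyl]butan-2-ol | C[C@@H](O[Si](C)(C)C(C)(C)C)C(O)(C[Si](C)(C)C)C[Si](C)(C)C | intermediate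
19 | (R)-2-(TBSO)-3-methylene-4-(trimethylsilyl)butane | C[C@@H](O[Si](C)(C)C(C)(C)C)C(=C)C[Si](C)(C)C | intermediate
20 | (R)-3-(bromomethyl)-2-(TBSO)but-3-ene | C[C@@H](O[Si](C)(C)C(C)(C)C)C(=C)CBr | intermediate
21 | 15 bearing at C12 an axial (α) CH2–C(=CH2)–CH(OTBS)CH3 chain (17R), 12β-methyl | O=C1[C@@](CC(=C)[C@@H](C)O[Si](C)(C)C(C)(C)C)(C)C[C@H]3[C@]4(C)CC[C@H](O[Si](C)(C)C(C)(C)C)C(C)(C)[C@H]4CC[C@]3(C)[C@H]1C(=O)OC | intermediate
22 | C15 ketone from 21 (side chain CH2–C(=O)–CH(OTBS)CH3) | O=C1[C@@](CC(=O)[C@@H](C)O[Si](C)(C)C(C)(C)C)(C)C[C@H]3[C@]4(C)CC[C@H](O[Si](C)(C)C(C)(C)C)C(C)(C)[C@H]4CC[C@]3(C)[C@H]1C(=O)OC | intermediate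
23 | doubly desilylated 22 (3α-OH, 17-OH) | O=C1[C@@](CC(=O)[C@@H](C)O)(C)C[C@H]3[C@]4(C)CC[C@H](O)C(C)(C)[C@H]4CC[C@]3(C)[C@H]1C(=O)OC | intermediate
24 | aldol adduct (bicyclo[3.2.1]octanone, C15 tertiary OH, C19 methyl ester, 17-OH) | O=C1[C@@]2(C)C[C@H]3[C@]4(C)CC[C@H](O)C(C)(C)[C@H]4CC[C@]3(C)[C@]1(C(=O)OC)[C@@](O)([C@@H](C)O)C2 | intermediate
25 | pentacyclic γ-lactone with 3α-OH, 15-OH and 13-ketone | O=C1[C@@]2(C)C[C@H]3[C@]4(C)CC[C@H](O)C(C)(C)[C@H]4CC[C@]3(C)[C@@]13C(=O)O[C@H](C)[C@@]3(O)C2 | intermediate
26 | 3,13-diketone γ-lactone | O=C1[C@@]2(C)C[C@H]3[C@]4(C)CCC(=O)C(C)(C)[C@H]4CC[C@]3(C)[C@@]13C(=O)O[C@H](C)[C@@]3(O)C2 | intermediate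
27 | saturated ε-lactone 13-ketone | O=C1[C@@]2(C)C[C@H]3[C@]4(C)CCC(=O)OC(C)(C)[C@H]4CC[C@]3(C)[C@@]13C(=O)O[C@H](C)[C@@]3(O)C2 | intermediate
28 | 1,2-dihydro derivative of the target | C=C1[C@@]2(C)C[C@H]3[C@]4(C)CCC(=O)OC(C)(C)[C@H]4CC[C@]3(C)[C@@]13C(=O)O[C@H](C)[C@@]3(O)C2 | intermediate
29 | 2-(phenylselanyl)-1,2-dihydro derivative of the target (C2 not defined) | C=C1[C@@]2(C)C[C@H]3[C@]4(C)CC([Se]c5ccccc5)C(=O)OC(C)(C)[C@H]4CC[C@]3(C)[C@@]13C(=O)O[C@H](C)[C@@]3(O)C2 | intermediate
30 | target | C=C1[C@@]2(C)C[C@H]3[C@]4(C)C=CC(=O)OC(C)(C)[C@H]4CC[C@]3(C)[C@@]13C(=O)O[C@H](C)[C@@]3(O)C2 | target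

**Summary**

Total step count: 22. Longest linear sequence: 19 steps (steps 1–12 and 16–22); steps 13–15 form the side branch to bromide 20.

Steps most likely to fail:

Step 8. The methylene carbon C7 may migrate instead of the quaternary C10, or the tertiary hydroxyl may capture the bromonium ion to give a bromo epoxide that does not rearrange. The fallback sets out from ketone 7 and returns at bromide 12. One-carbon homologation of 7 with trimethylsilyldiazomethane and BF3·OEt2, in which the methylene carbon migrates as in D-homo steroid syntheses, would give the 3α-(TBSO)-4,4,10β-trimethyl-trans-decalin-9-one F1. Methylation with LDA and MeI at the only enolizable position would give the 8-methyl-9-ketone F2. KHMDS and PhNTf2 would then give the tetrasubstituted enol triflate F3, and palladium-catalysed methoxycarbonylation (Pd(OAc)2, PPh3, CO, MeOH, Et3N) the unsaturated ester F4. DIBAL reduction would give the allylic alcohol F5, which PBr3 converts into 12.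

Step 12. The tetrasubstituted C8=C9 bond may be protonated at C8 instead of C9 or from the β-face of C9, and the Lewis acid may strip the silyl ether. The fallback sets out from enone 10 (with 13) and returns at 15. Keto ester 13 would be converted (Et3N, TMSCl; then LDA, TMSCl) into the bis(trimethylsilyl) dienol ether F6. Its TiCl4-mediated Mukaiyama–Michael addition to the exocyclic enone 10 would give the 1,5-diketo ester F7, in which H9 is equilibrated to the α (axial) position before ring C is closed. Wittig methylenation of the C8 ketone (Ph3P=CH2, THF) would give the 8-methylene keto ester F8. SnCl4 should then generate the C8 cation from the exocyclic alkene without touching C9 and close ring C to 15.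

Step 20. The peracid may also attack the strained bridging C13 ketone, or the hindered C3 ketone may react too slowly. The fallback sets out from diketone 26 and returns at 28. The C13 ketone would be methylenated first (Zn, CH2Br2, TiCl4) to give the 13-methylene 3-ketone F9. Ring A would then be enlarged by an olefin-tolerant Baeyer–Villiger oxidation with bis(trimethylsilyl) peroxide and TMSOTf (CH2Cl2, −40 °C) to give 28.

Further compounds
F1 | step 8 | 3α-(TBSO)-4,4,10β-trimethyl-trans-decalin-9-one | O=C1[C@]2(C)CC[C@H](O[Si](C)(C)C(C)(C)C)C(C)(C)[C@H]2CCC1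
F2 | step 8 | 3α-(TBSO)-4,4,8,10β-tetramethyl-trans-decalin-9-one (C8 epimers) | O=C1[C@]2(C)CC[C@H](O[Si](C)(C)C(C)(C)C)C(C)(C)[C@H]2CCC1C
F3 | step 8 | Δ8(9)-enol triflate of F2 | CC1=C(OS(=O)(=O)C(F)(F)F)[C@]2(C)CC[C@H](O[Si](C)(C)C(C)(C)C)C(C)(C)[C@H]2CC1
F4 | step 8 | methyl 3α-(TBSO)-4,4,8,10β-tetramethyl-Δ8(9)-octalin-9-carboxylate | CC1=C(C(=O)OC)[C@]2(C)CC[C@H](O[Si](C)(C)C(C)(C)C)C(C)(C)[C@H]2CC1
F5 | step 8 | 9-(hydroxymethyl)-3α-(TBSO)-4,4,8,10β-tetramethyl-Δ8(9)-octalin | CC1=C(CO)[C@]2(C)CC[C@H](O[Si](C)(C)C(C)(C)C)C(C)(C)[C@H]2CC1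
F6 | step 12 | 1-methoxy-1,3-bis(trimethylsilyloxy)penta-1,3-diene | CC=C(O[Si](C)(C)C)C=C(OC)O[Si](C)(C)C
F7 | step 12 | 9α-H 8-oxo-decalin bearing the CH2CH(CH3)C(=O)CH2CO2CH3 chain at C9 (C12 epimers) | O=C1[C@@H](CC(C)C(=O)CC(=O)OC)[C@]2(C)CC[C@H](O[Si](C)(C)C(C)(C)C)C(C)(C)[C@H]2CC1
F8 | step 12 | 8-methylene analogue of F7 | C=C1[C@@H](CC(C)C(=O)CC(=O)OC)[C@]2(C)CC[C@H](O[Si](C)(C)C(C)(C)C)C(C)(C)[C@H]2CC1
F9 | step 20 | 13-methylene 3-ketone γ-lactone | C=C1[C@@]2(C)C[C@H]3[C@]4(C)CCC(=O)C(C)(C)[C@H]4CC[C@]3(C)[C@@]13C(=O)O[C@H](C)[C@@]3(O)C2
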